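**Retrosynthetic overview**

1. The strategy rests on the 2,4-dihydroxy-6-alkylbenzoate ring (ring carbons C1–C6) and its C(=O)–O bond to O3 of the (R)-3-hydroxybutanoate: together they are a folded 3,5,7-triketo ester, and the ring bond between C1 (carboxyl-bearing) and C6 (oxopentyl-bearing) is an aldol bond.
2. Key disconnections: that C1–C6 ring bond (aldol, then aromatization) and the benzoate C(=O)–O bond (acylketene plus secondary alcohol). They lead to a diketo-dioxinone and the (R)-3-hydroxybutanoate of the bis-benzylated (R)-aryl-propanol.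
3. The diketo-dioxinone is cut at chain bond C6–C7 into a keto-dioxinone dianion and a Weinreb amide that carries the side-chain ketone as a dioxolane and the carbinol as a silyl ether. The amide and the butanoate unit both come from one silylated (R)-3-hydroxybutanoic acid; the aryl-propanol comes from aryl Grignard opening of (R)-propylene oxide.
4. Ring order: the resorcinol ring is bought; the only ring made is the resorcylate benzene ring, closed in the key step. Aqueous acid and then hydrogenolysis finish the route.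

Key step: step 11

Assumption: β-dicarbonyl and polycarbonyl intermediates are drawn as keto tautomers although they exist largely as enols, and chain positions C1–C9 of the triketo ester are counted from its ester carbonyl.

**Step 1**
Reactants: 1 methyl (R)-3-hydroxybutanoate
Product: 2 methyl (R)-3-[(tert-butyldimethylsilyl)oxy]butanoate
Conditions: TBSCl, imidazole, DMF, 0 °C to rt
Reagents that add atoms: tert-butyldimethylsilyl chloride (TBSCl), CC(C)(C)[Si](C)(C)Cl
Why: Imidazole-promoted silyl ether formation on a secondary alcohol is routine and does not touch the stereocentre.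

**Step 2**
Reactants: 2 methyl (R)-3-[(tert-butyldimethylsilyl)oxy]butanoate
Product: 3 (R)-3-[(tert-butyldimethylsilyl)oxy]butanoic acid
Conditions: LiOH, THF/MeOH/H2O, rt; then cold 1 M HCl to pH 3
Reagents that add atoms: lithium hydroxide, [Li+].[OH-]
Why: Ester saponification at room temperature should be much faster than E1cB loss of silanolate, so the β-silyloxy acid is expected with C3 unchanged.

**Step 3**
Reactants: 4 1,3-bis(benzyloxy)-5-bromobenzene; 5 (R)-propylene oxide [(R)-2-methyloxirane]
Product: 7 (R)-1-[3,5-bis(benzyloxy)phenyl]propan-2-ol, via arylmagnesium bromide 6 (not isolated)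
Conditions: Mg, THF, 65 °C; then CuI (10 mol%), 5, −30 to 0 °C; then 1 M aq. HCl
Reagents that add atoms: none
Why: Copper-catalysed opening of a terminal epoxide by an aryl Grignard reagent is an SN2 attack at the unsubstituted CH2, so the oxygen-bearing stereocentre of 5 is carried over unchanged as the (R)-carbinol.

**Step 4**
Reactants: 7 (R)-1-[3,5-bis(benzyloxy)phenyl]propan-2-ol; 3 (R)-3-[(tert-butyldimethylsilyl)oxy]butanoic acid
Product: 8 (R)-1-[3,5-bis(benzyloxy)phenyl]propan-2-yl (R)-3-[(tert-butyldimethylsilyl)oxy]butanoate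
Conditions: DIC, DMAP (cat.), CH2Cl2, 0 °C to rt
Reagents that add atoms: none
Why: Steglich esterification (carbodiimide activation with DMAP acyl transfer) of an unhindered secondary alcohol should proceed with retention at both stereocentres, since neither C–O bond at a stereocentre is broken.

**Step 5**
Reactants: 8 (R)-1-[3,5-bis(benzyloxy)phenyl]propan-2-yl (R)-3-[(tert-butyldimethylsilyl)oxy]butanoate
Product: 9 (R)-1-[3,5-bis(benzyloxy)phenyl]propan-2-yl (R)-3-hydroxybutanoate
Conditions: HF·pyridine, THF, 0 °C to rt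
Reagents that add atoms: none
Why: Fluoride-mediated Si–O cleavage under mildly acidic, non-basic conditions should free the β-hydroxyl without retro-aldol cleavage, β-elimination or acyl migration, and it leaves the benzyl ethers intact.

**Step 6**
Reactants: 3 (R)-3-[(tert-butyldimethylsilyl)oxy]butanoic acid
Product: 12 methyl (R)-5-[(tert-butyldimethylsilyl)oxy]-3-oxohexanoate, via acyl imidazolide 10 (not isolated), via acylmalonic half ester 11 (not isolated)
Conditions: CDI, THF, rt; then MeO2CCH2CO2K, MgCl2, THF, rt to 45 °C; then cold 1 M HCl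
Reagents that add atoms: potassium methyl malonate, COC(=O)CC(=O)[O-].[K+]
Why: In the Masamune–Brooks two-carbon homologation the acyl imidazolide C-acylates the magnesium enolate of the malonic half ester and the adduct decarboxylates to the β-keto ester under near-neutral conditions that spare the silyl ether and the stereocentre.

**Step 7**
Reactants: 12 methyl (R)-5-[(tert-butyldimethylsilyl)oxy]-3-oxohexanoate
Product: 13 methyl 2-{2-[(R)-2-((tert-butyldimethylsilyl)oxy)propyl]-1,3-dioxolan-2-yl}acetate
Conditions: (TMSOCH2)2, TMSOTf (5 mol%), CH2Cl2, −78 to −20 °C; then pyridine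
Reagents that add atoms: 1,2-bis(trimethylsilyloxy)ethane, C[Si](C)(C)OCCO[Si](C)(C)C
Why: Noyori ketalization (TMSOTf-catalysed exchange with the bis-silyl ether of ethylene glycol, driven by formation of hexamethyldisiloxane) runs at low temperature without protic acid, so the secondary silyl ether should survive while the ketone is converted to its dioxolane.

**Step 8**
Reactants: 13 methyl 2-{2-[(R)-2-((tert-butyldimethylsilyl)oxy)propyl]-1,3-dioxolan-2-yl}acetate
Product: 14 N-methoxy-N-methyl-2-{2-[(R)-2-((tert-butyldimethylsilyl)oxy)propyl]-1,3-dioxolan-2-yl}acetamide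
Conditions: MeNH(OMe)·HCl, i-PrMgCl, THF, −20 to 0 °C; then aq. NH4Cl
Reagents that add atoms: N,O-dimethylhydroxylamine hydrochloride, CNOC.Cl
Why: Direct aminolysis of a methyl ester by the magnesium amide of N,O-dimethylhydroxylamine is the standard one-step Weinreb amide synthesis, and any β-elimination that opens the dioxolane is reversible because the alkoxide stays tethered.

**Step 9**
Reactants: 15 2,2,6-trimethyl-4H-1,3-dioxin-4-one
Product: 17 2,2-dimethyl-6-(2-oxopropyl)-4H-1,3-dioxin-4-one, via lithium dienolate 16 (not isolated)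
Conditions: LiN(SiMe3)2 (LiHMDS), THF, −78 °C; then AcCl (0.5 equiv.), −78 °C
Reagents that add atoms: acetyl chloride, CC(=O)Cl
Why: γ-Deprotonation gives the vinylogous ester dienolate, which undergoes Claisen-type C-acylation at the exocyclic carbon with acetyl chloride, the excess enolate taking up the acidic proton of the product.

**Step 10**
Reactants: 17 2,2-dimethyl-6-(2-oxopropyl)-4H-1,3-dioxin-4-one; 14 N-methoxy-N-methyl-2-{2-[(R)-2-((tert-butyldimethylsilyl)oxy)propyl]-1,3-dioxolan-2-yl}acetamide
Product: 19 6-{2,4-dioxo-5-[2-((R)-2-((tert-butyldimethylsilyl)oxy)propyl)-1,3-dioxolan-2-yl]pentyl}-2,2-dimethyl-4H-1,3-dioxin-4-one, via dilithium dianion 18 (not isolated)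
Conditions: LiN(i-Pr)2 (LDA, 2.1 equiv.), THF, −78 °C; then 14, −78 to −20 °C; then AcOH
Reagents that add atoms: none
Why: Claisen-type acylation of a 1,3-dicarbonyl dianion takes place at its terminal, most nucleophilic carbon, and the chelated tetrahedral adduct of the Weinreb amide prevents over-addition and releases the diketone only on quench.

**Step 11**
Reactants: 19 6-{2,4-dioxo-5-[2-((R)-2-((tert-butyldimethylsilyl)oxy)propyl)-1,3-dioxolan-2-yl]pentyl}-2,2-dimethyl-4H-1,3-dioxin-4-one; 9 (R)-1-[3,5-bis(benzyloxy)phenyl]propan-2-yl (R)-3-hydroxybutanoate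
Product: 23 (R)-1-[3,5-bis(benzyloxy)phenyl]propan-2-yl (R)-3-{[2,4-dihydroxy-6-({2-[(R)-2-((tert-butyldimethylsilyl)oxy)propyl]-1,3-dioxolan-2-yl}methyl)benzoyl]oxy}butanoate, via acylketene 20 (not isolated), via triketo ester 21 (not isolated), via aldol adduct 22 (not isolated)
Conditions: PhMe, 110 °C; then K2CO3, i-PrOH/CH2Cl2, rt; then AcOH
Reagents that add atoms: none
Why: Heating 19 triggers a retro-[4+2] fragmentation with loss of acetone to acylketene 20, which the secondary hydroxyl of 9 captures under neutral conditions to give triketo ester 21, so the ortho,ortho-disubstituted benzoate C(=O)–O bond is made before the ring exists. Carbonate then enolizes the C2 methylene (between ester C1 and ketone C3), which adds to the C7 ketone in a 6-(enolendo)-exo-trig aldol closure to 22, and E1cB dehydration with enolization of the C3 and C5 carbonyls gives the benzene ring, chain C2 and C7 becoming ring C1 and C6. The closest known reaction type is dioxinone thermolysis with alcohol capture followed by base-then-acid aromatization of 3,5,7-triketo esters to 6-alkylresorcylates. No stereocentre is created (the two sp3 centres of 22 are erased on aromatization), and none of the three existing ones is α to a carbonyl, so none can epimerize by enolization. The step needs C2-to-C7 aldol selectivity over lactonization to a pyranone and over other aldol modes: the dioxolane removes the C9 carbonyl, so C7 is the only ketone outside the β-keto ester and C8 is a hindered neopentyl-type methylene, and carbonate in a non-nucleophilic alcohol favours C-cyclization. The β-acyloxy butanoate meets only carbonate at room temperature, well below the basicity needed to enolize a simple ester.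

**Step 12**
Reactants: 23 (R)-1-[3,5-bis(benzyloxy)phenyl]propan-2-yl (R)-3-{[2,4-dihydroxy-6-({2-[(R)-2-((tert-butyldimethylsilyl)oxy)propyl]-1,3-dioxolan-2-yl}methyl)benzoyl]oxy}butanoate
Product: 24 (R)-1-[3,5-bis(benzyloxy)phenyl]propan-2-yl (R)-3-({2,4-dihydroxy-6-[(R)-4-hydroxy-2-oxopentyl]benzoyl}oxy)butanoate
Conditions: 1 M aq. HCl/THF, rt
Reagents that add atoms: water, O
Why: Acid-catalysed hydrolysis of the dioxolane (through its oxocarbenium ion) and protodesilylation of the secondary silyl ether should both occur under the same mild aqueous acid, which leaves the esters, the benzyl ethers and the C–O stereocentres untouched.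

**Step 13**
Reactants: 24 (R)-1-[3,5-bis(benzyloxy)phenyl]propan-2-yl (R)-3-({2,4-dihydroxy-6-[(R)-4-hydroxy-2-oxopentyl]benzoyl}oxy)butanoate
Product: 25 hansforester K
Conditions: H2 (1 atm), 10% Pd/C, EtOAc/MeOH, rt
Reagents that add atoms: none
Why: Hydrogenolysis of aryl benzyl ethers over Pd/C at 1 atm and room temperature should not reduce the homobenzylic ester C–O bonds, the ketone or the arenes, so the neutral last step leaves all three stereocentres as set.

**Compound list**

1 | methyl (R)-3-hydroxybutanoate | C[C@@H](O)CC(=O)OC | starting material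
2 | methyl (R)-3-[(tert-butyldimethylsilyl)oxy]butanoate | C[C@@H](O[Si](C)(C)C(C)(C)C)CC(=O)OC | intermediate
3 | (R)-3-[(tert-butyldimethylsilyl)oxy]butanoic acid | C[C@@H](O[Si](C)(C)C(C)(C)C)CC(=O)O | intermediate
4 | 1,3-bis(benzyloxy)-5-bromobenzene | Brc1cc(OCc2ccccc2)cc(OCc2ccccc2)c1 | starting material
5 | (R)-propylene oxide [(R)-2-methyloxirane] | C[C@@H]1CO1 | starting material
6 | [3,5-bis(benzyloxy)phenyl]magnesium bromide | Br[Mg]c1cc(OCc2ccccc2)cc(OCc2ccccc2)c1 | intermediate (not isolated)
7 | (R)-1-[3,5-bis(benzyloxy)phenyl]propan-2-ol | C[C@H](Cc1cc(OCc2ccccc2)cc(OCc2ccccc2)c1)O | intermediate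
8 | (R)-1-[3,5-bis(benzyloxy)phenyl]propan-2-yl (R)-3-[(tert-butyldimethylsilyl)oxy]butanoate | C[C@H](Cc1cc(OCc2ccccc2)cc(OCc2ccccc2)c1)OC(=O)C[C@@H](C)O[Si](C)(C)C(C)(C)C | intermediate
9 | (R)-1-[3,5-bis(benzyloxy)phenyl]propan-2-yl (R)-3-hydroxybutanoate | C[C@H](Cc1cc(OCc2ccccc2)cc(OCc2ccccc2)c1)OC(=O)C[C@@H](C)O | intermediate
10 | 1-{(R)-3-[(tert-butyldimethylsilyl)oxy]butanoyl}-1H-imidazole | C[C@@H](O[Si](C)(C)C(C)(C)C)CC(=O)n1ccnc1 | intermediate (not isolated)
11 | (5R)-5-[(tert-butyldimethylsilyl)oxy]-2-(methoxycarbonyl)-3-oxohexanoic acid (present as its magnesium chelate; C2 undefined) | C[C@@H](O[Si](C)(C)C(C)(C)C)CC(=O)C(C(=O)O)C(=O)OC | intermediate (not isolated)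
12 | methyl (R)-5-[(tert-butyldimethylsilyl)oxy]-3-oxohexanoate | C[C@@H](O[Si](C)(C)C(C)(C)C)CC(=O)CC(=O)OC | intermediate
13 | methyl 2-{2-[(R)-2-((tert-butyldimethylsilyl)oxy)propyl]-1,3-dioxolan-2-yl}acetate | C[C@@H](O[Si](C)(C)C(C)(C)C)CC1(CC(=O)OC)OCCO1 | intermediate
14 | N-methoxy-N-methyl-2-{2-[(R)-2-((tert-butyldimethylsilyl)oxy)propyl]-1,3-dioxolan-2-yl}acetamide | C[C@@H](O[Si](C)(C)C(C)(C)C)CC1(CC(=O)N(C)OC)OCCO1 | intermediate
15 | 2,2,6-trimethyl-4H-1,3-dioxin-4-one | CC1=CC(=O)OC(C)(C)O1 | starting material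
16 | lithium 2,2-dimethyl-6-methylidene-6H-1,3-dioxin-4-olate (dienolate of 15) | [Li+].C=C1C=C([O-])OC(C)(C)O1 | intermediate (not isolated)
17 | 2,2-dimethyl-6-(2-oxopropyl)-4H-1,3-dioxin-4-one | CC(=O)CC1=CC(=O)OC(C)(C)O1 | intermediate
18 | dilithium dianion of 17 (bis-enolate) | [Li+].[Li+].C=C([O-])C=C1C=C([O-])OC(C)(C)O1 | intermediate (not isolated)
19 | 6-{2,4-dioxo-5-[2-((R)-2-((tert-butyldimethylsilyl)oxy)propyl)-1,3-dioxolan-2-yl]pentyl}-2,2-dimethyl-4H-1,3-dioxin-4-one | CC1(C)OC(=CC(=O)O1)CC(=O)CC(=O)CC2(C[C@@H](C)O[Si](C)(C)C(C)(C)C)OCCO2 | intermediate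
20 | 8-{2-[(R)-2-((tert-butyldimethylsilyl)oxy)propyl]-1,3-dioxolan-2-yl}oct-1-ene-1,3,5,7-tetrone (acylketene) | O=C=CC(=O)CC(=O)CC(=O)CC1(C[C@@H](C)O[Si](C)(C)C(C)(C)C)OCCO1 | intermediate (not isolated)
21 | (R)-1-[3,5-bis(benzyloxy)phenyl]propan-2-yl (R)-3-{[3,5,7-trioxo-8-(2-((R)-2-((tert-butyldimethylsilyl)oxy)propyl)-1,3-dioxolan-2-yl)octanoyl]oxy}butanoate (triketo ester) | C[C@H](Cc1cc(OCc2ccccc2)cc(OCc2ccccc2)c1)OC(=O)C[C@@H](C)OC(=O)CC(=O)CC(=O)CC(=O)CC3(C[C@@H](C)O[Si](C)(C)C(C)(C)C)OCCO3 | intermediate (not isolated)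
22 | (R)-1-[3,5-bis(benzyloxy)phenyl]propan-2-yl (R)-3-{[2-hydroxy-4,6-dioxo-2-({2-[(R)-2-((tert-butyldimethylsilyl)oxy)propyl]-1,3-dioxolan-2-yl}methyl)cyclohexane-1-carbonyl]oxy}butanoate (aldol adduct; cyclohexane C1 and C2 undefined) | C[C@H](Cc1cc(OCc2ccccc2)cc(OCc2ccccc2)c1)OC(=O)C[C@@H](C)OC(=O)C3C(=O)CC(=O)CC3(O)CC4(C[C@@H](C)O[Si](C)(C)C(C)(C)C)OCCO4 | intermediate (not isolated)
23 | (R)-1-[3,5-bis(benzyloxy)phenyl]propan-2-yl (R)-3-{[2,4-dihydroxy-6-({2-[(R)-2-((tert-butyldimethylsilyl)oxy)propyl]-1,3-dioxolan-2-yl}methyl)benzoyl]oxy}butanoate | C[C@H](Cc1cc(OCc2ccccc2)cc(OCc2ccccc2)c1)OC(=O)C[C@@H](C)OC(=O)c3c(O)cc(O)cc3CC4(C[C@@H](C)O[Si](C)(C)C(C)(C)C)OCCO4 | intermediate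
24 | (R)-1-[3,5-bis(benzyloxy)phenyl]propan-2-yl (R)-3-({2,4-dihydroxy-6-[(R)-4-hydroxy-2-oxopentyl]benzoyl}oxy)butanoate | C[C@H](Cc1cc(OCc2ccccc2)cc(OCc2ccccc2)c1)OC(=O)C[C@@H](C)OC(=O)c1c(O)cc(O)cc1CC(=O)C[C@@H](C)O | intermediate
25 | hansforester K: (R)-1-(3,5-dihydroxyphenyl)propan-2-yl (R)-3-({2,4-dihydroxy-6-[(R)-4-hydroxy-2-oxopentyl]benzoyl}oxy)butanoate | C[C@H](Cc1cc(O)cc(O)c1)OC(=O)C[C@@H](C)OC(=O)c1c(O)cc(O)cc1CC(=O)C[C@@H](C)O | target

**Step count**

Total steps: 13. Longest linear sequence: 9 steps (steps 1, 2, 6, 7, 8, 10, 11, 12, 13).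

**Steps most likely to fail**

Step 11 (acylketene capture and aldol aromatization). Under carbonate the enolized triketo ester may close through oxygen to a 4-hydroxy-2-pyranone with expulsion of the alcohol, or the butanoate may lose its β-acyloxy group by elimination. The alcohol may also capture the acylketene too slowly, so that the ketene cyclizes on itself. The fallback sets out from 19 and 9 and returns at 23. It closes the ring before the base-sensitive ester exists and still forms the hindered ester by neutral ketene capture. Treatment of 19 with Et3N in CH2Cl2 should effect the same C-to-C aldol aromatization within the dioxinone and give the benzodioxinone 7-hydroxy-2,2-dimethyl-5-({2-[(R)-2-((tert-butyldimethylsilyl)oxy)propyl]-1,3-dioxolan-2-yl}methyl)-4H-1,3-benzodioxin-4-one F1. Irradiation of F1 at 300 nm in CH2Cl2 in the presence of 9 should then expel acetone and give the ortho-quinone ketene F2, which the hydroxyl of 9 captures to give 23 directly.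

Step 10 (dianion acylation). The dianion may remove a proton from the α-methylene of 14 instead of adding to it, addition to the neopentyl-type amide carbonyl may be slow, or acylation may occur at oxygen. The fallback sets out from 14 and 17 and returns at 19, replacing the acylation by an aldol addition and an oxidation. Reduction of 14 with i-Bu2AlH (THF, −78 °C) should give the aldehyde 2-{2-[(R)-2-((tert-butyldimethylsilyl)oxy)propyl]-1,3-dioxolan-2-yl}acetaldehyde F3. Addition of dianion 18 (from 17 and LDA) to F3 should give the β-hydroxy ketone F4 as a mixture of carbinol epimers, which is of no consequence. Oxidation of F4 with Dess–Martin periodinane (NaHCO3, CH2Cl2) should give 19.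

Step 7 (ketalization beside a silyl ether). The Lewis acid may remove the silyl group, after which the δ-hydroxy ester lactonizes, or the largely enolized β-keto ester may ketalize only sluggishly. The fallback sets out from 1 and returns at 13. It carries the carbinol as an acid-stable benzyl ether through a classical Brønsted-acid ketalization and installs the silyl group afterwards. Benzylation of 1 with benzyl 2,2,2-trichloroacetimidate and catalytic TfOH should give methyl (R)-3-(benzyloxy)butanoate F5. Crossed Claisen condensation of F5 with an excess of the lithium enolate of methyl acetate (THF, −78 °C) should give methyl (R)-5-(benzyloxy)-3-oxohexanoate F6. Ethylene glycol and TsOH in benzene with a water separator should give the benzyl ketal ester methyl 2-{2-[(R)-2-(benzyloxy)propyl]-1,3-dioxolan-2-yl}acetate F7. Hydrogenolysis (H2, 10% Pd/C, EtOAc) should give the hydroxy ester methyl 2-{2-[(R)-2-hydroxypropyl]-1,3-dioxolan-2-yl}acetate F8, which is silylated at once with TBSOTf and 2,6-lutidine to give 13.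

**Further compounds**

F1 | step 11 | 7-hydroxy-2,2-dimethyl-5-({2-[(R)-2-((tert-butyldimethylsilyl)oxy)propyl]-1,3-dioxolan-2-yl}methyl)-4H-1,3-benzodioxin-4-one | CC1(C)OC(=O)c2c(O1)cc(O)cc2CC3(C[C@@H](C)O[Si](C)(C)C(C)(C)C)OCCO3
F2 | step 11 | 3-hydroxy-6-(oxomethylidene)-5-({2-[(R)-2-((tert-butyldimethylsilyl)oxy)propyl]-1,3-dioxolan-2-yl}methyl)cyclohexa-2,4-dien-1-one (ortho-quinone ketene) | O=C=C1C(=O)C=C(O)C=C1CC2(C[C@@H](C)O[Si](C)(C)C(C)(C)C)OCCO2
F3 | step 10 | 2-{2-[(R)-2-((tert-butyldimethylsilyl)oxy)propyl]-1,3-dioxolan-2-yl}acetaldehyde | C[C@@H](O[Si](C)(C)C(C)(C)C)CC1(CC=O)OCCO1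
F4 | step 10 | 6-{4-hydroxy-2-oxo-5-[2-((R)-2-((tert-butyldimethylsilyl)oxy)propyl)-1,3-dioxolan-2-yl]pentyl}-2,2-dimethyl-4H-1,3-dioxin-4-one (carbinol epimers) | CC1(C)OC(=CC(=O)O1)CC(=O)CC(O)CC2(C[C@@H](C)O[Si](C)(C)C(C)(C)C)OCCO2
F5 | step 7 | methyl (R)-3-(benzyloxy)butanoate | C[C@@H](OCc1ccccc1)CC(=O)OC
F6 | step 7 | methyl (R)-5-(benzyloxy)-3-oxohexanoate | C[C@@H](OCc1ccccc1)CC(=O)CC(=O)OC
F7 | step 7 | methyl 2-{2-[(R)-2-(benzyloxy)propyl]-1,3-dioxolan-2-yl}acetate | C[C@@H](OCc1ccccc1)CC1(CC(=O)OC)OCCO1
F8 | step 7 | methyl 2-{2-[(R)-2-hydroxypropyl]-1,3-dioxolan-2-yl}acetate | C[C@@H](O)CC1(CC(=O)OC)OCCO1
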